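**Plan**
1. The target is an amentoflavone-type biflavone: two apigenin units joined from C3' (ring B, unit 1) to C8 (ring A, unit 2), with a prenyl ether on O7 of unit 2 only. The retrosynthesis cuts, in order: five phenol ester C–O bonds; the C2–C1' bond between pyranone ring C and ring B of unit 1; the O7–prenyl bond; the C3'–C8 biaryl bond; the C8–I bond.
2. Forward, no ring is built. Rings A, C and B of unit 2 come intact from 4',5,7-trimethoxyflavone, ring B of unit 1 is attached at C8 by Suzuki coupling, and rings A and C of unit 1 arrive last as an intact chromone.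
3. O7 of unit 2 is singled out by its acidity (demethylation, peracetylation, thiolysis of the 7-acetate, Mitsunobu prenylation) while unit 1 is still absent, so O7 of unit 1 never competes.
4. Enabling feature: C2–H of the chromone (vinylic, on the carbon bonded to ring oxygen O1, β-terminus of the vinylogous ester O1–C2=C3–C4=O) is its most acidic C–H and is zincated selectively. C1' of ring B is para to O4' and meta to the biaryl bond, an unhindered C–Cl carried in from the boronic acid.
5. Because ring C of unit 1 is attached rather than built, no acidic or oxidative flavone-forming step meets the prenyl ether, and only mild methanolysis follows the union.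
6. Stereochemistry: the target has no stereocentre and none is created.

Key step: step 8

Remark: the target SMILES gives no axial descriptor, so the C3'–C8 biaryl axis is treated as configurationally unassigned and is not controlled. Compounds 1, 3, 8 and 10 are taken as commercial.

**Step 1**
Reactants: 1 4',5,7-trimethoxyflavone
Product: 2 8-iodo-5,7-dimethoxy-2-(4-methoxyphenyl)-4H-chromen-4-one
Conditions: NIS (1.05 equiv), TFA (0.3 equiv), MeCN, 0 °C to rt
Reagents that add atoms: N-iodosuccinimide, O=C1CCC(=O)N1I
Why: Electrophilic aromatic iodination; in 5,7-dialkoxyflavones C8 (ortho to O7 and O1, para to O5, less hindered than C6 between two methoxy groups) is the established halogenation site when no free 5-OH directs to C6, while ring B and C3 are deactivated by the pyranone.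

**Step 2**
Reactants: 2 8-iodo-5,7-dimethoxy-2-(4-methoxyphenyl)-4H-chromen-4-one; 3 (5-chloro-2-methoxyphenyl)boronic acid
Product: 4 8-(5-chloro-2-methoxyphenyl)-5,7-dimethoxy-2-(4-methoxyphenyl)-4H-chromen-4-one
Conditions: Pd(PPh3)4 (5 mol %), K2CO3, DMF/H2O (9:1), 90 °C
Reagents that add atoms: none
Why: Suzuki–Miyaura coupling; zerovalent palladium with triphenylphosphine inserts into the C8–I bond but not into the aryl C–Cl bond, so the chloride survives as the handle for step 8, and couplings of 8-iodo-5,7-dimethoxyflavones with ortho-alkoxyarylboron reagents are a standard entry to this biaryl type.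

**Step 3**
Reactants: 4 8-(5-chloro-2-methoxyphenyl)-5,7-dimethoxy-2-(4-methoxyphenyl)-4H-chromen-4-one
Product: 5 8-(5-chloro-2-hydroxyphenyl)-5,7-dihydroxy-2-(4-hydroxyphenyl)-4H-chromen-4-one
Conditions: BBr3 (excess), CH2Cl2, −78 °C to rt; aqueous work-up
Reagents that add atoms: none
Why: Lewis acid ether cleavage (BBr3 demethylation) of all four aryl methyl ethers, placed before any acid-sensitive group is present; the aryl chloride and the flavone core are inert to BBr3.

**Step 4**
Reactants: 5 8-(5-chloro-2-hydroxyphenyl)-5,7-dihydroxy-2-(4-hydroxyphenyl)-4H-chromen-4-one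
Product: 6 8-(2-acetoxy-5-chlorophenyl)-2-(4-acetoxyphenyl)-4-oxo-4H-chromene-5,7-diyl diacetate
Conditions: Ac2O, pyridine, DMAP (cat.), rt to 50 °C
Reagents that add atoms: acetic anhydride, CC(=O)OC(C)=O
Why: Exhaustive O-acetylation (DMAP-catalysed acyl transfer) converts all four phenols, including the hydrogen-bonded 5-OH, into acetates so that the next step can single out O7.

**Step 5**
Reactants: 6 8-(2-acetoxy-5-chlorophenyl)-2-(4-acetoxyphenyl)-4-oxo-4H-chromene-5,7-diyl diacetate
Product: 7 5-acetoxy-8-(2-acetoxy-5-chlorophenyl)-2-(4-acetoxyphenyl)-7-hydroxy-4H-chromen-4-one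
Conditions: PhSH (1.5 equiv), imidazole (0.5 equiv), NMP, 0 °C to rt
Reagents that add atoms: none
Why: Chemoselective thiolysis (imidazole-mediated acyl transfer to thiophenol); the 7-acetate is the most reactive aryl ester because the 7-oxide, para to the C4 carbonyl, is the best phenoxide leaving group, the known basis of regioselective 7-O-deacetylation of peracetylated flavones.

**Step 6**
Reactants: 7 5-acetoxy-8-(2-acetoxy-5-chlorophenyl)-2-(4-acetoxyphenyl)-7-hydroxy-4H-chromen-4-one; 8 3-methylbut-2-en-1-ol (prenol)
Product: 9 5-acetoxy-8-(2-acetoxy-5-chlorophenyl)-2-(4-acetoxyphenyl)-7-(3-methylbut-2-en-1-yloxy)-4H-chromen-4-one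
Conditions: PPh3, DIAD, THF, 0 °C to rt
Reagents that add atoms: none
Why: Mitsunobu etherification; the acidic 7-OH attacks the activated primary allylic alcohol at CH2 (SN2) to give the linear prenyl ether under neutral conditions that leave the three acetates in place, which a carbonate-mediated alkylation might scramble.

**Step 7**
Reactants: 10 5,7-dihydroxy-4H-chromen-4-one
Product: 11 4-oxo-4H-chromene-5,7-diyl bis(2,2-dimethylpropanoate)
Conditions: PivCl (3 equiv), Et3N, DMAP (cat.), CH2Cl2, rt to 40 °C
Reagents that add atoms: pivaloyl chloride, CC(C)(C)C(Cl)=O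
Why: Acylation (DMAP catalysis) protects both phenols as pivalates, which have no enolisable hydrogen and tolerate the zinc amide base of step 8.

**Step 8**
Reactants: 11 4-oxo-4H-chromene-5,7-diyl bis(2,2-dimethylpropanoate) (1.5 equiv); 9 5-acetoxy-8-(2-acetoxy-5-chlorophenyl)-2-(4-acetoxyphenyl)-7-(3-methylbut-2-en-1-yloxy)-4H-chromen-4-one
Product: 13 tri-O-acetyl-di-O-pivaloyl-7''-O-prenylamentoflavone, via chromon-2-ylzinc chloride 12 (not isolated)
Conditions: TMPZnCl·LiCl (0.95 equiv relative to 11), THF, 25 °C; then 9, Pd(OAc)2 (5 mol %), XPhos (10 mol %), THF, 50 °C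
Reagents that add atoms: TMPZnCl·LiCl (2,2,6,6-tetramethylpiperidinylzinc chloride–lithium chloride), CC1(C)CCCC(C)(C)N1[Zn]Cl.[Li+].[Cl-] (its zinc and chlorine are held only in 12; none of its atoms stays in 13)
Why: TMPZnCl·LiCl, used without added Lewis acid and in slight deficit to 11, removes the most acidic proton of the chromone, the vinylic C2–H on the carbon bonded to O1 at the β-terminus of the vinylogous ester O1–C2=C3–C4=O, to give the ester-tolerant C2-zinc species 12; zerovalent palladium formed in situ from Pd(OAc)2 and XPhos then inserts into the C1'–Cl bond of 9, transmetalation with 12 follows, and reductive elimination forms the C2–C1' bond (one-pot C–H zincation/Negishi coupling). The closest known reaction type is the amide-base C2-zincation of chromones followed by Negishi arylation, an established flavone synthesis, extended here from aryl iodides to an aryl chloride by the bulky biarylphosphine. No ring is closed and no stereocentre is created; the biaryl axis is untouched. The deprotonation must select C2 over C3 and over the ring A C–H between the two pivalates, which the higher acidity of C2–H, the absence of a Lewis acid at the C4 carbonyl and the weak directing power of pivalates towards a zinc amide should secure. The coupling must select C–Cl insertion over the aryl C–O ester bonds and the allylic C–O bond of the prenyl ether, which the electron-rich bulky ligand, the poor binding of the trisubstituted alkene to palladium and the absence of any nucleophile other than 12 should secure. Organozinc halides do not add to aryl esters or to the chromone carbonyls, so the five esters and both pyranones should survive, and keeping the zinc amide in deficit should prevent zinc enolate formation from the acetates.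

**Step 9**
Reactants: 13 tri-O-acetyl-di-O-pivaloyl-7''-O-prenylamentoflavone
Product: 14 7''-O-prenylamentoflavone (target)
Conditions: K2CO3 (6 equiv), MeOH/THF, rt; then AcOH to pH 6
Reagents that add atoms: none
Why: Base-mediated transesterification (methanolysis) cleaves the five aryl esters, all good phenoxide leaving groups, while the allylic aryl ether and both flavone cores are stable to carbonate in methanol at room temperature, and the acetic acid work-up avoids acid cleavage of the prenyl ether.

**Compound list**
1 | 5,7-dimethoxy-2-(4-methoxyphenyl)-4H-chromen-4-one (4',5,7-trimethoxyflavone) | COc1ccc(cc1)-c1cc(=O)c2c(OC)cc(OC)cc2o1 | starting material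
2 | 8-iodo-5,7-dimethoxy-2-(4-methoxyphenyl)-4H-chromen-4-one | COc1ccc(cc1)-c1cc(=O)c2c(OC)cc(OC)c(I)c2o1 | intermediate
3 | (5-chloro-2-methoxyphenyl)boronic acid | COc1ccc(Cl)cc1B(O)O | starting material
4 | 8-(5-chloro-2-methoxyphenyl)-5,7-dimethoxy-2-(4-methoxyphenyl)-4H-chromen-4-one | COc1ccc(cc1)-c1cc(=O)c2c(OC)cc(OC)c(-c3cc(Cl)ccc3OC)c2o1 | intermediate
5 | 8-(5-chloro-2-hydroxyphenyl)-5,7-dihydroxy-2-(4-hydroxyphenyl)-4H-chromen-4-one | Oc1ccc(cc1)-c1cc(=O)c2c(O)cc(O)c(-c3cc(Cl)ccc3O)c2o1 | intermediate
6 | 8-(2-acetoxy-5-chlorophenyl)-2-(4-acetoxyphenyl)-4-oxo-4H-chromene-5,7-diyl diacetate | CC(=O)Oc1ccc(cc1)-c1cc(=O)c2c(OC(C)=O)cc(OC(C)=O)c(-c3cc(Cl)ccc3OC(C)=O)c2o1 | intermediate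
7 | 5-acetoxy-8-(2-acetoxy-5-chlorophenyl)-2-(4-acetoxyphenyl)-7-hydroxy-4H-chromen-4-one | CC(=O)Oc1ccc(cc1)-c1cc(=O)c2c(OC(C)=O)cc(O)c(-c3cc(Cl)ccc3OC(C)=O)c2o1 | intermediate
8 | 3-methylbut-2-en-1-ol (prenol) | CC(C)=CCO | starting material
9 | 5-acetoxy-8-(2-acetoxy-5-chlorophenyl)-2-(4-acetoxyphenyl)-7-(3-methylbut-2-en-1-yloxy)-4H-chromen-4-one | CC(C)=CCOc1cc(OC(C)=O)c2c(=O)cc(-c3ccc(OC(C)=O)cc3)oc2c1-c1cc(Cl)ccc1OC(C)=O | intermediate
10 | 5,7-dihydroxy-4H-chromen-4-one | O=c1ccoc2cc(O)cc(O)c12 | starting material
11 | 4-oxo-4H-chromene-5,7-diyl bis(2,2-dimethylpropanoate) | O=c1ccoc2cc(OC(=O)C(C)(C)C)cc(OC(=O)C(C)(C)C)c12 | intermediate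
12 | [5,7-bis(pivaloyloxy)-4-oxo-4H-chromen-2-yl]zinc chloride (lithium chloride complex, in THF) | O=c1cc([Zn]Cl)oc2cc(OC(=O)C(C)(C)C)cc(OC(=O)C(C)(C)C)c12 | intermediate
13 | 8-[2-acetoxy-5-(5,7-bis(pivaloyloxy)-4-oxo-4H-chromen-2-yl)phenyl]-2-(4-acetoxyphenyl)-7-(3-methylbut-2-en-1-yloxy)-4-oxo-4H-chromen-5-yl acetate | CC(C)=CCOc1cc(OC(C)=O)c2c(=O)cc(-c3ccc(OC(C)=O)cc3)oc2c1-c1cc(-c2cc(=O)c3c(OC(=O)C(C)(C)C)cc(OC(=O)C(C)(C)C)cc3o2)ccc1OC(C)=O | intermediate
14 | 8-[5-(5,7-dihydroxy-4-oxo-4H-chromen-2-yl)-2-hydroxyphenyl]-5-hydroxy-2-(4-hydroxyphenyl)-7-(3-methylbut-2-en-1-yloxy)-4H-chromen-4-one (7''-O-prenylamentoflavone) | CC(C)=CCOc1cc(O)c2c(=O)cc(-c3ccc(O)cc3)oc2c1-c1cc(-c2cc(=O)c3c(O)cc(O)cc3o2)ccc1O | target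

**Totals**
Total step count: 9. Longest linear sequence: 8 steps (steps 1, 2, 3, 4, 5, 6, 8, 9).

**Steps most likely to fail**

Step 8. The deprotonation may go astray (zincation at C3 or on ring A between the pivalates, or attack of the amide base on an ester), the zinc species may be protonated before it couples, or insertion into the electron-rich C–Cl bond may be too slow. The fallback removes the basic organometallic. Setting out from 9, Miyaura borylation of the aryl chloride (B2pin2, Pd(OAc)2, XPhos, KOAc, dioxane, 80 °C) would give 4-acetoxy-3-[5-acetoxy-2-(4-acetoxyphenyl)-7-(3-methylbut-2-en-1-yloxy)-4-oxo-4H-chromen-8-yl]phenylboronic acid pinacol ester F1. F1 would then be joined to chromone 11 at C2 by an oxidative boron-Heck arylation under divalent palladium catalysis (Pd(TFA)2, 2,2'-bipyridine, O2 or benzoquinone as terminal oxidant), a known way from chromones to flavones in which the aryl group adds to C2 and β-hydride loss restores the pyranone. This comes back to the route at 13.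

Step 5. Thiolysis may lose site selectivity, because the flanking 8-aryl group shields the 7-acetate and the other aryl acetates may be cleaved in competition or in addition. The fallback replaces selective deacylation by acidity-controlled alkylation. Setting out from 5, prenyl bromide (1.05 equiv) with KHCO3 (1 equiv) in DMF at rt should alkylate only the most acidic phenol to give 8-(5-chloro-2-hydroxyphenyl)-5-hydroxy-2-(4-hydroxyphenyl)-7-(3-methylbut-2-en-1-yloxy)-4H-chromen-4-one F2. Acetylation of the three remaining phenols of F2 (Ac2O, pyridine, DMAP) comes back to the route at 9.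

Step 2. Protodeboronation of the ortho-methoxy arylboronic acid may outrun transmetalation at the doubly flanked C8–palladium centre, or the iodide may be reduced. The fallback reverses the polarity of the coupling. Setting out from 2, Miyaura borylation (B2pin2, Pd(dppf)Cl2, KOAc, dioxane, 90 °C) would give 5,7-dimethoxy-2-(4-methoxyphenyl)-8-(4,4,5,5-tetramethyl-1,3,2-dioxaborolan-2-yl)-4H-chromen-4-one F3. Suzuki coupling of F3 with commercial 2-bromo-4-chloroanisole (Pd(PPh3)4, K2CO3, dioxane/H2O), in which the bromide reacts in preference to the chloride, comes back to the route at 4.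

**Further compounds**
F1 | step 8 | 4-acetoxy-3-[5-acetoxy-2-(4-acetoxyphenyl)-7-(3-methylbut-2-en-1-yloxy)-4-oxo-4H-chromen-8-yl]phenylboronic acid pinacol ester | CC(C)=CCOc1cc(OC(C)=O)c2c(=O)cc(-c3ccc(OC(C)=O)cc3)oc2c1-c1cc(B2OC(C)(C)C(C)(C)O2)ccc1OC(C)=O
F2 | step 5 | 8-(5-chloro-2-hydroxyphenyl)-5-hydroxy-2-(4-hydroxyphenyl)-7-(3-methylbut-2-en-1-yloxy)-4H-chromen-4-one | CC(C)=CCOc1cc(O)c2c(=O)cc(-c3ccc(O)cc3)oc2c1-c1cc(Cl)ccc1O
F3 | step 2 | 5,7-dimethoxy-2-(4-methoxyphenyl)-8-(4,4,5,5-tetramethyl-1,3,2-dioxaborolan-2-yl)-4H-chromen-4-one | COc1ccc(cc1)-c1cc(=O)c2c(OC)cc(OC)c(B3OC(C)(C)C(C)(C)O3)c2o1
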